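**Plan**
- Retrosynthesis: the two palmitate C–O bonds; C11=C12 and C11'=C12' (C15 + C10 + C15 Wittig couplings); in the ε half the C9'–vinyl bond, C7'=C8', the C1'–C2' bond of ring ε (key step) and C4'=C5' (ring-closing metathesis).
- Enabling feature: in ring ε the allylic oxygen on C3' and the side-chain carbon C7' on C6' are 1,4-related. Tied on one face as a lactone (O–C7'=O), they hold a CH2I group on C3' (C2') over an isopropenyl group on C6', whose inner carbon is the gem-dimethyl carbon C1'.
- Forward, ε half: the lactone ring is closed by metathesis (C4'=C5', Z by ring), then ring ε by the C1'–C2' closure to a 2-oxabicyclo[2.2.2]octenone; lactol, Wittig, vinyl Grignard, Mitsunobu esterification with palmitic acid, phosphonium salt.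
- Forward, β half and assembly: C15 salt from (4R,6R)-actinol and a C6 enynol; ε salt + C10 dialdehyde, then + β salt; last, palmitoylation of the 3-hydroxyl.
- Stereochemistry: C3' from (R)-but-3-ene-1,2-diol, inverted in the Mitsunobu step; C6' from the cis lactone, enforced by the bridge of the key step; C3 from actinol; chain alkenes E by stabilised Wittig, hydroalumination and thermal equilibration.

Key step: step 6

Assumption: carotenoid numbering is used (ring ε C1'–C6' with C7' on C6', ring β C1–C6), and compounds 1, 3, 18, 21 and 23 are taken to be purchasable.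

**Route**

Step 1
Reactants: 1 (R)-but-3-ene-1,2-diol
Product: 2 (R)-2-hydroxybut-3-en-1-yl 4-methylbenzenesulfonate
Conditions: TsCl (1.0 equiv), Bu2SnO (2 mol %), Et3N, CH2Cl2, 0 °C to rt
Reagents that add atoms: 4-methylbenzenesulfonyl chloride, Cc1ccc(cc1)S(Cl)(=O)=O
Why: Stannylene-acetal-catalysed sulfonylation takes the primary hydroxyl of a 1,2-diol selectively (regioselective monotosylation) and leaves the stereocentre that becomes C3' untouched.

Step 2
Reactants: 3 2,4-dimethylpenta-1,3-diene
Product: 6 3-methyl-2-(prop-1-en-2-yl)but-3-enoic acid, via potassium 2,4-dimethylpentadienide 4 (not isolated), via (2,4-dimethylpenta-2,4-dienyl)magnesium bromide 5 (not isolated)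
Conditions: n-BuLi, KOt-Bu, hexane/THF, −78 to 0 °C; MgBr2·OEt2, −78 °C; CO2, −78 °C to rt; aq. HCl
Reagents that add atoms: carbon dioxide, O=C=O
Why: Deprotonation of a methyl group gives the symmetric pentadienyl anion, and its magnesium derivative, like an allylic Grignard reagent, should be carboxylated through a six-membered SE2' transition state at the central carbon, which places the carboxyl carbon (C7') on a CH flanked by two isopropenyl groups (C6').

Step 3
Reactants: 2 (R)-2-hydroxybut-3-en-1-yl 4-methylbenzenesulfonate; 6 3-methyl-2-(prop-1-en-2-yl)but-3-enoic acid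
Product: 7 (R)-1-(tosyloxy)but-3-en-2-yl 3-methyl-2-(prop-1-en-2-yl)but-3-enoate
Conditions: DCC, DMAP (5 mol %), CH2Cl2, 0 °C
Reagents that add atoms: none
Why: Carbodiimide (Steglich) esterification proceeds with retention at the carbinol carbon, and 0 °C with catalytic DMAP should keep the doubly β,γ-unsaturated acid from sliding into conjugation.

Step 4
Reactants: 7 (R)-1-(tosyloxy)but-3-en-2-yl 3-methyl-2-(prop-1-en-2-yl)but-3-enoate
Product: 8 (3R,6R)-4-methyl-3-(prop-1-en-2-yl)-6-(tosyloxymethyl)-3,6-dihydro-2H-pyran-2-one (cis lactone)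
Conditions: second-generation Grubbs catalyst RuCl2(=CHPh)(PCy3)(SIMes) (5 mol %), 1,4-benzoquinone (10 mol %), toluene, 60 °C, 0.005 M; chromatography
Reagents that add atoms: none
Why: Ring-closing metathesis: the carbene loads at the vinyl group and closes on one of the two diastereotopic isopropenyl groups to the trisubstituted ring alkene (Z by ring size), which makes C3 of the lactone (C6') a stereocentre by group selection under the influence of C6; both epimers are to be expected, the cis lactone 8 is separated and taken on, and only this epimer can react in step 6.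

Step 5
Reactants: 8 (3R,6R)-4-methyl-3-(prop-1-en-2-yl)-6-(tosyloxymethyl)-3,6-dihydro-2H-pyran-2-one
Product: 9 (3R,6R)-6-(iodomethyl)-4-methyl-3-(prop-1-en-2-yl)-3,6-dihydro-2H-pyran-2-one
Conditions: NaI, acetone, reflux
Reagents that add atoms: sodium iodide, [Na+].[I-]
Why: Finkelstein exchange (SN2 at the primary carbon) turns the sulfonate into the iodide needed for nickel without touching either stereocentre.

Step 6
Reactants: 9 (3R,6R)-6-(iodomethyl)-4-methyl-3-(prop-1-en-2-yl)-3,6-dihydro-2H-pyran-2-one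
Product: 10 (1S,4R)-5,8,8-trimethyl-2-oxabicyclo[2.2.2]oct-5-en-3-one
Conditions: Mn(dpm)3 (20 mol %; dpm = dipivaloylmethanate), Ni(acac)2 (5 mol %), PhSiH3 (2 equiv), K2CO3 (1.5 equiv), (CF3)2CHOH (2 equiv), 1,2-dichloroethane/propylene carbonate, 23 °C, 0.01 M, degassed
Reagents that add atoms: none
Why: Proposed new method: a trivalent manganese hydride formed from Mn(dpm)3 and PhSiH3 should transfer a hydrogen atom to the CH2 terminus of the isopropenyl group (Markovnikov metal-hydride hydrogen atom transfer), and the tertiary radical at C1' should be captured by the alkylnickel species that low-valent nickel forms from the C2' iodide, reductive elimination from trivalent nickel giving the C1'–C2' bond; the closest known reaction type is the intermolecular manganese/nickel dual-catalytic Markovnikov hydroalkylation of 1,1-disubstituted alkenes with primary alkyl iodides, which builds quaternary carbons, and what is new is its use to close a ring. The one bond closes ring ε (C1'–C6') and with it the second six-membered ring of the 2-oxabicyclo[2.2.2]octene, both by C(sp3)–C(sp3) reductive elimination from a seven-membered nickelacycle (formally 6-exo-tet at C2'). No stereocentre is created, since C1' carries two methyl groups and C2' is a methylene, but only the cis lactone can reach the boat in which the two carbons lie within bonding distance, so the lactone bridge fixes C6' relative to C3' and the trans epimer cannot give a product. The step needs hydrogen atom transfer at the 1,1-disubstituted alkene and not at the ring alkene, which is trisubstituted, flanked by two branched carbons and deactivated by the allylic acyloxy group. It also needs coupling to outrun reduction of the radical, a 1,2-vinyl shift and β-acyloxy loss from the alkylnickel, which the cis-held intramolecular arrangement and high dilution should favour. Both partners are of like polarity (an alkene and an alkyl iodide), so the union rests on the radical/nickel relay and not on a carbocation or enolate next to the doubly allylic C6'–H.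

Step 7
Reactants: 10 (1S,4R)-5,8,8-trimethyl-2-oxabicyclo[2.2.2]oct-5-en-3-one
Product: 11 (1S,4R)-5,8,8-trimethyl-2-oxabicyclo[2.2.2]oct-5-en-3-ol (both C3 epimers)
Conditions: i-Bu2AlH (1.1 equiv), CH2Cl2, −78 °C; aq. potassium sodium tartrate
Reagents that add atoms: none
Why: Half-reduction of a lactone by i-Bu2AlH at low temperature should stop at the bridged lactol, a masked form of the C7' aldehyde; the new hemiacetal centre is of no consequence.

Step 8
Reactants: 11 (1S,4R)-5,8,8-trimethyl-2-oxabicyclo[2.2.2]oct-5-en-3-ol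
Product: 13 (E)-4-[(1R,4S)-4-hydroxy-2,6,6-trimethylcyclohex-2-en-1-yl]but-3-en-2-one, via (1R,4S)-4-hydroxy-2,6,6-trimethylcyclohex-2-ene-1-carbaldehyde 12 (not isolated)
Conditions: Ph3P=CHC(O)CH3 (1.5 equiv), toluene, 90 °C
Reagents that add atoms: 1-(triphenylphosphoranylidene)propan-2-one, CC(=O)C=P(c1ccccc1)(c1ccccc1)c1ccccc1
Why: The lactol is in equilibrium with hydroxy aldehyde 12, which a stabilised ylide should intercept under neutral conditions (Wittig reaction on a lactol) to give the E enone without epimerising the α carbon C6'.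

Step 9
Reactants: 13 (E)-4-[(1R,4S)-4-hydroxy-2,6,6-trimethylcyclohex-2-en-1-yl]but-3-en-2-one
Product: 14 (1E)-1-[(1R,4S)-4-hydroxy-2,6,6-trimethylcyclohex-2-en-1-yl]-3-methylpenta-1,4-dien-3-ol (both epimers at the new carbinol carbon)
Conditions: CH2=CHMgBr (2.5 equiv), THF, −40 to 0 °C; then water
Reagents that add atoms: vinylmagnesium bromide, C=C[Mg]Br
Why: 1,2-Addition of the vinyl Grignard reagent to the enone (the free hydroxyl uses up one equivalent) gives the tertiary bis-allylic carbinol; the new carbinol centre is uncontrolled and is lost in step 11.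

Step 10
Reactants: 14 (1E)-1-[(1R,4S)-4-hydroxy-2,6,6-trimethylcyclohex-2-en-1-yl]-3-methylpenta-1,4-dien-3-ol; 15 hexadecanoic acid (palmitic acid)
Product: 16 (1R,4R)-4-[(1E)-3-hydroxy-3-methylpenta-1,4-dien-1-yl]-3,5,5-trimethylcyclohex-2-en-1-yl hexadecanoate
Conditions: PPh3, DIAD, toluene, 0 °C to rt
Reagents that add atoms: none
Why: Mitsunobu esterification: the secondary allylic alcohol is activated as the alkoxyphosphonium ion and displaced by palmitate with inversion (SN2), which turns the cis 3'S alcohol into the trans 3'R ester of the target, while the tertiary alcohol cannot be activated.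

Step 11
Reactants: 16 (1R,4R)-4-[(1E)-3-hydroxy-3-methylpenta-1,4-dien-1-yl]-3,5,5-trimethylcyclohex-2-en-1-yl hexadecanoate
Product: 17 {(2E,4E)-5-[(1R,4R)-4-(hexadecanoyloxy)-2,6,6-trimethylcyclohex-2-en-1-yl]-3-methylpenta-2,4-dien-1-yl}triphenylphosphonium bromide
Conditions: PPh3·HBr, CH2Cl2/MeOH, 0 °C to rt
Reagents that add atoms: triphenylphosphine hydrobromide, [Br-].[PH+](c1ccccc1)(c1ccccc1)c1ccccc1
Why: Acid ionises the tertiary bis-allylic alcohol to a pentadienyl cation that triphenylphosphine captures at the primary terminus (the vinyl-carbinol route to C15 Wittig salts), giving the E trisubstituted alkene under thermodynamic control, while the secondary allylic ester should ionise far more slowly.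

Step 12
Reactants: 17 the ε C15 phosphonium bromide; 18 (2E,4E,6E)-2,7-dimethylocta-2,4,6-trienedial
Product: 20 (1R,4R)-3,5,5-trimethyl-4-[(1E,3E,5E,7E,9E,11E)-3,7,12-trimethyl-13-oxotrideca-1,3,5,7,9,11-hexaen-1-yl]cyclohex-2-en-1-yl hexadecanoate, via ε-phosphorane 19 (not isolated)
Conditions: 18 (3 equiv), 1,2-epoxybutane/CH2Cl2, reflux, dark, argon; then heptane, reflux
Reagents that add atoms: none
Why: Wittig reaction in which epoxide and bromide generate the ylide 19 without added strong base, with an excess of the dialdehyde to stop at mono-olefination; the ester should survive and any Z isomer at the new C11'=C12' bond is equilibrated to E by heating.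

Step 13
Reactants: 21 (4R,6R)-4-hydroxy-2,2,6-trimethylcyclohexan-1-one (actinol)
Product: 22 (4R,6R)-4-[(2-methoxypropan-2-yl)oxy]-2,2,6-trimethylcyclohexan-1-one
Conditions: 2-methoxypropene, pyridinium p-toluenesulfonate (cat.), CH2Cl2, 0 °C
Reagents that add atoms: 2-methoxypropene, COC(C)=C
Why: Acid-catalysed addition of the hydroxyl to the enol ether gives the mixed acetal, which protects the alcohol against the organolithium and the hydride; no stereocentre is affected.

Step 14
Reactants: 22 (4R,6R)-4-[(2-methoxypropan-2-yl)oxy]-2,2,6-trimethylcyclohexan-1-one; 23 (E)-3-methylpent-2-en-4-yn-1-ol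
Product: 25 (2E)-5-{(4R,6R)-1-hydroxy-4-[(2-methoxypropan-2-yl)oxy]-2,2,6-trimethylcyclohexyl}-3-methylpent-2-en-4-yn-1-ol (both C1 epimers), via dilithio enynolate 24 (not isolated)
Conditions: 23, n-BuLi (2 equiv), THF, −78 to −20 °C; then 22, −78 °C to rt; water
Reagents that add atoms: none
Why: The lithium acetylide of dianion 24 adds 1,2 to the hindered ketone; the new tertiary carbinol centre is uncontrolled and is removed in step 16.

Step 15
Reactants: 25 the acetylenic diol
Product: 26 (2E,4E)-5-{(4R,6R)-1-hydroxy-4-[(2-methoxypropan-2-yl)oxy]-2,2,6-trimethylcyclohexyl}-3-methylpenta-2,4-dien-1-ol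
Conditions: NaAlH2(OCH2CH2OMe)2, THF/toluene, 0 °C to rt; aq. NaOH
Reagents that add atoms: none
Why: trans-Hydroalumination of the alkyne directed by the propargylic alkoxide, then protonolysis, gives the E alkene (C7=C8).

Step 16
Reactants: 26 the dienediol
Product: 28 {(2E,4E)-5-[(4R)-4-hydroxy-2,6,6-trimethylcyclohex-1-en-1-yl]-3-methylpenta-2,4-dien-1-yl}triphenylphosphonium bromide, via allylic bromide 27 (not isolated)
Conditions: 48 % aq. HBr, CH2Cl2, −10 °C; then PPh3, CH2Cl2/EtOAc, rt
Reagents that add atoms: hydrogen bromide, Br; triphenylphosphine, c1ccc(cc1)P(c1ccccc1)c1ccccc1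
Why: Acid removes the acetal and ionises the tertiary and primary allylic alcohols, the ring loses the C5 proton to give the conjugated triene and bromide adds at the primary terminus to give 27 (dehydration with allylic transposition), which triphenylphosphine alkylates (SN2); C3 is not involved.

Step 17
Reactants: 20 the C25 aldehyde; 28 the β C15 phosphonium bromide
Product: 30 (3R,3'R,6'R)-3-hydroxy-β,ε-caroten-3'-yl hexadecanoate (lutein 3'-palmitate), via β-phosphorane 29 (not isolated)
Conditions: 1,2-epoxybutane/CH2Cl2, reflux, dark, argon; then heptane, reflux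
Reagents that add atoms: none
Why: Wittig reaction between ylide 29 and the C25 aldehyde closes the C40 chain at C11=C12; heating equilibrates Z isomers to the all-E polyene, and the free hydroxyl and the ester should tolerate the epoxide-generated base.

Step 18
Reactants: 30 lutein 3'-palmitate; 31 hexadecanoyl chloride (palmitoyl chloride)
Product: 32 (3R,3'R,6'R)-β,ε-carotene-3,3'-diyl dihexadecanoate (helenien)
Conditions: pyridine, DMAP (cat.), CH2Cl2, 0 °C to rt, dark, argon
Reagents that add atoms: none
Why: Acylation of the remaining secondary homoallylic hydroxyl with the acid chloride, with retention at C3, gives the diester.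

**Compound list**
1 | (R)-but-3-ene-1,2-diol | C=C[C@@H](O)CO | starting material
2 | (R)-2-hydroxybut-3-en-1-yl 4-methylbenzenesulfonate | C=C[C@@H](O)COS(=O)(=O)c1ccc(C)cc1 | intermediate
3 | 2,4-dimethylpenta-1,3-diene | CC(C)=CC(C)=C | starting material
4 | potassium 2,4-dimethylpentadienide | [K+].[CH2-]C(C)=CC(C)=C | intermediate
5 | (2,4-dimethylpenta-2,4-dienyl)magnesium bromide | Br[Mg]CC(C)=CC(C)=C | intermediate
6 | 3-methyl-2-(prop-1-en-2-yl)but-3-enoic acid | CC(=C)C(C(C)=C)C(O)=O | intermediate
7 | (R)-1-(tosyloxy)but-3-en-2-yl 3-methyl-2-(prop-1-en-2-yl)but-3-enoate | C=C[C@@H](OC(=O)C(C(C)=C)C(C)=C)COS(=O)(=O)c1ccc(C)cc1 | intermediate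
8 | (3R,6R)-4-methyl-3-(prop-1-en-2-yl)-6-(tosyloxymethyl)-3,6-dihydro-2H-pyran-2-one | O=C1[C@H](C(C)=C)C(C)=C[C@@H](O1)COS(=O)(=O)c2ccc(C)cc2 | intermediate
9 | (3R,6R)-6-(iodomethyl)-4-methyl-3-(prop-1-en-2-yl)-3,6-dihydro-2H-pyran-2-one | O=C1[C@H](C(C)=C)C(C)=C[C@@H](O1)CI | intermediate
10 | (1S,4R)-5,8,8-trimethyl-2-oxabicyclo[2.2.2]oct-5-en-3-one | O=C1[C@H]2C(C)=C[C@@H](O1)CC2(C)C | intermediate
11 | (1S,4R)-5,8,8-trimethyl-2-oxabicyclo[2.2.2]oct-5-en-3-ol (both C3 epimers) | OC1[C@H]2C(C)=C[C@@H](O1)CC2(C)C | intermediate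
12 | (1R,4S)-4-hydroxy-2,6,6-trimethylcyclohex-2-ene-1-carbaldehyde | O=C[C@H]1C(C)=C[C@@H](O)CC1(C)C | intermediate
13 | (E)-4-[(1R,4S)-4-hydroxy-2,6,6-trimethylcyclohex-2-en-1-yl]but-3-en-2-one | CC(=O)/C=C/[C@H]1C(C)=C[C@@H](O)CC1(C)C | intermediate
14 | (1E)-1-[(1R,4S)-4-hydroxy-2,6,6-trimethylcyclohex-2-en-1-yl]-3-methylpenta-1,4-dien-3-ol (carbinol epimers) | C=CC(C)(O)/C=C/[C@H]1C(C)=C[C@@H](O)CC1(C)C | intermediate
15 | hexadecanoic acid | CCCCCCCCCCCCCCCC(O)=O | starting material
16 | (1R,4R)-4-[(1E)-3-hydroxy-3-methylpenta-1,4-dien-1-yl]-3,5,5-trimethylcyclohex-2-en-1-yl hexadecanoate | C=CC(C)(O)/C=C/[C@H]1C(C)=C[C@H](OC(=O)CCCCCCCCCCCCCCC)CC1(C)C | intermediate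
17 | {(2E,4E)-5-[(1R,4R)-4-(hexadecanoyloxy)-2,6,6-trimethylcyclohex-2-en-1-yl]-3-methylpenta-2,4-dien-1-yl}triphenylphosphonium bromide | C(/C=C(C)/C=C/[C@H]1C(C)=C[C@H](OC(=O)CCCCCCCCCCCCCCC)CC1(C)C)[P+](c1ccccc1)(c1ccccc1)c1ccccc1.[Br-] | intermediate
18 | (2E,4E,6E)-2,7-dimethylocta-2,4,6-trienedial | O=C/C(C)=C/C=C/C=C(C)/C=O | starting material
19 | ylide of 17, (1R,4R)-3,5,5-trimethyl-4-[(1E,3E)-3-methyl-5-(triphenylphosphoranylidene)penta-1,3-dien-1-yl]cyclohex-2-en-1-yl hexadecanoate | C(=P(c1ccccc1)(c1ccccc1)c1ccccc1)/C=C(C)/C=C/[C@H]1C(C)=C[C@H](OC(=O)CCCCCCCCCCCCCCC)CC1(C)C | intermediate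
20 | (1R,4R)-3,5,5-trimethyl-4-[(1E,3E,5E,7E,9E,11E)-3,7,12-trimethyl-13-oxotrideca-1,3,5,7,9,11-hexaen-1-yl]cyclohex-2-en-1-yl hexadecanoate | O=C/C(C)=C/C=C/C=C(C)/C=C/C=C(C)/C=C/[C@H]1C(C)=C[C@H](OC(=O)CCCCCCCCCCCCCCC)CC1(C)C | intermediate
21 | (4R,6R)-4-hydroxy-2,2,6-trimethylcyclohexan-1-one | O[C@@H]1C[C@@H](C)C(=O)C(C)(C)C1 | starting material
22 | (4R,6R)-4-[(2-methoxypropan-2-yl)oxy]-2,2,6-trimethylcyclohexan-1-one | COC(C)(C)O[C@@H]1C[C@@H](C)C(=O)C(C)(C)C1 | intermediate
23 | (E)-3-methylpent-2-en-4-yn-1-ol | C#C/C(C)=C/CO | starting material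
24 | dilithium salt of 23 (O-lithio, C-lithio) | [Li]C#C/C(C)=C/CO[Li] | intermediate
25 | (2E)-5-{(4R,6R)-1-hydroxy-4-[(2-methoxypropan-2-yl)oxy]-2,2,6-trimethylcyclohexyl}-3-methylpent-2-en-4-yn-1-ol (C1 epimers) | COC(C)(C)O[C@@H]1C[C@@H](C)C(O)(C#C/C(C)=C/CO)C(C)(C)C1 | intermediate
26 | (2E,4E)-5-{(4R,6R)-1-hydroxy-4-[(2-methoxypropan-2-yl)oxy]-2,2,6-trimethylcyclohexyl}-3-methylpenta-2,4-dien-1-ol (C1 epimers) | COC(C)(C)O[C@@H]1C[C@@H](C)C(O)(/C=C/C(C)=C/CO)C(C)(C)C1 | intermediate
27 | (R)-4-[(1E,3E)-5-bromo-3-methylpenta-1,3-dien-1-yl]-3,5,5-trimethylcyclohex-3-en-1-ol | O[C@@H]1CC(C)=C(/C=C/C(C)=C/CBr)C(C)(C)C1 | intermediate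
28 | {(2E,4E)-5-[(4R)-4-hydroxy-2,6,6-trimethylcyclohex-1-en-1-yl]-3-methylpenta-2,4-dien-1-yl}triphenylphosphonium bromide | O[C@@H]1CC(C)=C(/C=C/C(C)=C/C[P+](c2ccccc2)(c2ccccc2)c2ccccc2)C(C)(C)C1.[Br-] | intermediate
29 | ylide of 28, (R)-3,5,5-trimethyl-4-[(1E,3E)-3-methyl-5-(triphenylphosphoranylidene)penta-1,3-dien-1-yl]cyclohex-3-en-1-ol | O[C@@H]1CC(C)=C(/C=C/C(C)=C/C=P(c2ccccc2)(c2ccccc2)c2ccccc2)C(C)(C)C1 | intermediate
30 | (3R,3'R,6'R)-3-hydroxy-β,ε-caroten-3'-yl hexadecanoate (all-E) | O[C@@H]1CC(C)=C(/C=C/C(C)=C/C=C/C(C)=C/C=C/C=C(C)/C=C/C=C(C)/C=C/[C@H]2C(C)=C[C@H](OC(=O)CCCCCCCCCCCCCCC)CC2(C)C)C(C)(C)C1 | intermediate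
31 | hexadecanoyl chloride | CCCCCCCCCCCCCCCC(Cl)=O | starting material
32 | helenien, (3R,3'R,6'R)-β,ε-carotene-3,3'-diyl dihexadecanoate (all-E) | CCCCCCCCCCCCCCCC(=O)O[C@@H]1CC(C)=C(/C=C/C(C)=C/C=C/C(C)=C/C=C/C=C(C)/C=C/C=C(C)/C=C/[C@H]2C(C)=C[C@H](OC(=O)CCCCCCCCCCCCCCC)CC2(C)C)C(C)(C)C1 | target

**Count**
Total: 18 steps. Longest linear sequence: 13 steps (steps 1, 3 to 12, 17, 18).

**Steps most likely to fail**

1. Step 6. The tertiary radical may be quenched before it couples (hydrogenation of the isopropenyl group), may undergo a 1,2-vinyl shift, or the alkylnickel may lose the β-acyloxy group, so that ring closure does not compete. The fallback uses known chemistry, sets out from 9 and returns at 10, and forms the same bond by radical addition to a carbonyl group. The iodide is oxidised with trimethylamine N-oxide in DMSO (Kornblum-type oxidation) to (2R,5R)-4-methyl-6-oxo-5-(prop-1-en-2-yl)-5,6-dihydro-2H-pyran-2-carbaldehyde F1. Hydrogen-atom-transfer-initiated radical cyclisation of the alkene onto the carbonyl group (Fe(acac)3, PhSiH3, EtOH, 60 °C), a known reaction type for alkene-tethered carbonyl compounds, should give 7-hydroxy-5,8,8-trimethyl-2-oxabicyclo[2.2.2]oct-5-en-3-one F2 (bridgeheads as in 10, C7 epimers). Acylation with PhOC(S)Cl and pyridine gives the O-phenyl thionocarbonate of this alcohol F3, and Barton–McCombie deoxygenation (Bu3SnH in high concentration, Et3B, air, toluene, rt) returns to 10.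

2. Step 4. The ring closure may differentiate the two diastereotopic isopropenyl groups poorly or in the wrong sense, and a ruthenium hydride may move the ring alkene into conjugation. The fallback sets out from 7 and returns at 8, and sets C3 by protonation instead of group selection. The ring is closed as in step 4 without regard to selectivity, so that the C3 epimer (3S,6R)-4-methyl-3-(prop-1-en-2-yl)-6-(tosyloxymethyl)-3,6-dihydro-2H-pyran-2-one F4 results, alone or mixed with 8. Soft enolisation (TMSOTf, Et3N, CH2Cl2, −78 °C) gives the silyl ketene acetal (6R)-4-methyl-3-(prop-1-en-2-yl)-6-(tosyloxymethyl)-2-(trimethylsilyloxy)-6H-pyran F5, in which C3 is planar. Kinetic protonation at C3 (AcOH, THF, −78 °C) from the face remote from the C6 substituent should give the cis lactone 8.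

3. Step 10. Substitution with allylic transposition, or elimination to a diene, may compete with clean inversion at a carbinol carbon that lies next to a neopentyl-type CH2.

**Further compounds**
F1 | step 6 | (2R,5R)-4-methyl-6-oxo-5-(prop-1-en-2-yl)-5,6-dihydro-2H-pyran-2-carbaldehyde | O=C1[C@H](C(C)=C)C(C)=C[C@@H](O1)C=O
F2 | step 6 | 7-hydroxy-5,8,8-trimethyl-2-oxabicyclo[2.2.2]oct-5-en-3-one (bridgeheads as in 10, C7 epimers) | O=C1[C@H]2C(C)=C[C@@H](O1)C(O)C2(C)C
F3 | step 6 | O-phenyl thionocarbonate of F2 | O=C1[C@H]2C(C)=C[C@@H](O1)C(OC(=S)Oc3ccccc3)C2(C)C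
F4 | step 4 | (3S,6R)-4-methyl-3-(prop-1-en-2-yl)-6-(tosyloxymethyl)-3,6-dihydro-2H-pyran-2-one | O=C1[C@@H](C(C)=C)C(C)=C[C@@H](O1)COS(=O)(=O)c2ccc(C)cc2
F5 | step 4 | (6R)-4-methyl-3-(prop-1-en-2-yl)-6-(tosyloxymethyl)-2-(trimethylsilyloxy)-6H-pyran | C[Si](C)(C)OC1=C(C(C)=C)C(C)=C[C@@H](O1)COS(=O)(=O)c2ccc(C)cc2
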